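**Assumptions (one line):** geranyl-MgCl/CuI opens the terminal epoxide at its CH2 (SN2, α-selective). The C′ epimers arise from the non-selective epoxidation in Step 1, are carried as a ~1:1 mixture, and are separated at the end. The McMurry closure gives mainly the E alkene.

## Retrosynthetic overview
- Target ← desilylation of macrocycle 13, which is closed last at C11=C12 by intramolecular McMurry coupling of keto-aldehyde 12.
- 12 ← two iterative Claisen [3,3] chain extensions (isopropenyl Grignard addition, then vinyl-ether Claisen) of keto-aldehyde 6. They form the E alkenes C3=C4 and C7=C8 and the bonds C5–C6 and C9–C10.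
- 6 ← periodate cleavage of the ring epoxide of 5, which comes from (R)-limonene dioxide opened at its terminal epoxide by a geranyl nucleophile. The limonene ring is opened here, and the 14-membered ring is formed last.
- C1 comes from (R)-limonene and is never touched. C′ (the carbinol carbon) is the non-selectively formed terminal-epoxide centre, carried as an epimer mixture and separated at the end.

## Route

**Step 1**
Reactants: 1 (R)-limonene
Product: 2 (4R)-limonene dioxide, 1-methyl-4-(2-methyloxiran-2-yl)-7-oxabicyclo[4.1.0]heptane, epoxide stereocentres as a mixture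
Conditions: mCPBA (2.3 equiv), NaHCO3, CH2Cl2, 0 °C → rt
Reagents that add atoms: mCPBA, OOC(=O)c1cccc(Cl)c1 (gives the epoxide O atoms)
Why: Prilezhaev epoxidation of both alkenes, with C4 untouched. The ring-epoxide centres are erased in Step 4. The epoxide centre on C8 becomes C′ and is formed non-selectively, so both C′ epimers are carried forward.

**Step 2**
Reactants: 2 limonene dioxide; 3 geranyl chloride, (2E)-1-chloro-3,7-dimethylocta-2,6-diene
Product: 4 (5E)-6,10-dimethyl-2-[(4R)-1-methyl-7-oxabicyclo[4.1.0]heptan-4-yl]undeca-5,9-dien-2-ol, C′ epimeric, ring epoxide intact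
Conditions: 3 + Mg, THF, to give geranylMgCl; then CuI (10 mol %), 2, THF, −20 → 0 °C
Reagents that add atoms: none (the geranyl group comes from 3)
Why: Cu-catalysed SN2 opening at the unhindered CH2 of the 1,1-disubstituted epoxide, which is far more reactive than the trisubstituted ring epoxide. This installs the complete C′ side chain with its E alkene. The C′ configuration is fixed in Step 1 and unchanged here, because the attacked carbon is not the stereocentre.

**Step 3**
Reactants: 4
Product: 5 tertiary TBS ether of 4
Conditions: TBSOTf, 2,6-lutidine, CH2Cl2, −78 → 0 °C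
Reagents that add atoms: TBSOTf, C[Si](C)(C(C)(C)C)OS(=O)(=O)C(F)(F)F (gives the TBS group)
Why: silylation of the hindered tertiary alcohol prevents cineole-type ether or lactol formation onto the ring epoxide or the aldehyde in the next steps.

**Step 4**
Reactants: 5
Product: 6 (3R)-6-oxo-3-[(4E)-1-(TBSO)-1,5,9-trimethyldeca-4,8-dien-1-yl]heptanal (keto-aldehyde; C3 = CHO, C12 = methyl ketone, C′ epimeric)
Conditions: H5IO6, THF/Et2O (1:1), 0 °C → rt
Reagents that add atoms: H5IO6, O=I(O)(O)(O)(O)O (net source of the extra carbonyl O atom)
Why: H5IO6 first hydrates the epoxide to the 1,2-diol, using its own water, which is regenerated on cleavage. Malaprade cleavage of the diol then gives the aldehyde and the methyl ketone and erases the ring-epoxide stereocentres. C1 is β to the aldehyde and not enolisable, so it is preserved.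

**Step 5**
Reactants: 6; 7 isopropenylmagnesium bromide
Product: 8 secondary allylic alcohol CH2=C(Me)–C3H(OH)–C2H2–C1 (C3 carbinol epimeric, C1 R, ketone and OTBS intact)
Conditions: 7 (1.05 equiv), THF, −78 °C
Reagents that add atoms: none beyond reactant 7, CC(=C)[Mg]Br
Why: Grignard 1,2-addition, chemoselective for the aldehyde over the methyl ketone at low temperature. The new C3 carbinol centre is destroyed in Step 6.

**Step 6 (key sigmatropic step)**
Reactants: 8; 9 ethyl vinyl ether
Product: 10 aldehyde OHC7–C6H2–C5H2–C4(Me)=C3H–C2H2–C1 (E alkene, C1 R)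
Conditions: Hg(OAc)2 (10 mol %), NaOAc, 9 (neat), 35 °C, 24 h; then remove 9, toluene, sealed tube, 150 °C
Reagents that add atoms: none beyond reactant 9, C=COCC (gives C6 and C7)
Why: Hg(II)-catalysed vinyl-ether exchange gives the allyl vinyl ether, which undergoes Claisen [3,3]-rearrangement. The chair transition state puts C2 equatorial, giving the E-trisubstituted C3=C4 alkene. The C5–C6 bond forms and the aldehyde appears directly. The C3 carbinol configuration is irrelevant because that centre becomes sp2.

**Step 7**
Reactants: 10; 7 isopropenylmagnesium bromide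
Product: 11 allylic alcohol CH2=C(Me)–C7H(OH)–C6H2–C5H2–C4(Me)=C3H–C2H2–C1
Conditions: 7 (1.05 equiv), THF, −78 °C
Reagents that add atoms: none beyond reactant 7
Why: the same aldehyde-selective Grignard addition. The new C7 carbinol centre is destroyed in Step 8.

**Step 8 (key sigmatropic step)**
Reactants: 11; 9 ethyl vinyl ether
Product: 12 seco keto-aldehyde OHC11–C10H2–C9H2–C8(Me)=C7H–C6H2–C5H2–C4(Me)=C3H–C2H2–C1(R)(C′…)–C14H2–C13H2–C12(=O)CH3
Conditions: Hg(OAc)2 (10 mol %), NaOAc, 9 (neat), 35 °C; then toluene, sealed tube, 150 °C
Reagents that add atoms: none beyond reactant 9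
Why: a second vinyl-ether exchange/Claisen [3,3]-rearrangement. The chair transition state again gives the E-C7=C8 alkene and forms the C9–C10 bond.

**Step 9**
Reactants: 12
Product: 13 TBS ether of the 14-membered macrocycle (C1 R, C′ epimeric, all-E triene)
Conditions: TiCl3(DME)1.5, Zn–Cu, DME, reflux, substrate added by syringe pump over 12 h (≈2 mM)
Reagents that add atoms: none
Why: intramolecular McMurry aldehyde–ketone coupling forms the trisubstituted C11=C12 bond and closes the ring. High dilution favours cyclisation over oligomerisation, and the E alkene is expected to predominate.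

**Step 10**
Reactants: 13
Product: 14 colleterpenol (C′ (S) epimer isolated)
Conditions: TBAF (5 equiv), THF, 60 °C; then preparative HPLC (AgNO3-silica) to separate the C′ epimers and any Z alkene
Reagents that add atoms: none
Why: fluoride cleavage of the tertiary TBS ether. C1 (R) comes from limonene and is untouched. The C′ epimers are diastereomers because C1 is fixed, so the (S)-configured one is isolated by chromatography.

## Compound list
1 | (R)-(+)-limonene | CC1=CC[C@@H](CC1)C(C)=C | starting material
2 | (4R)-limonene dioxide (epoxide centres unspecified) | CC12OC1C[C@@H](CC2)C1(C)CO1 | intermediate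
3 | geranyl chloride | CC(C)=CCC/C(C)=C/CCl | starting material
4 | epoxy tertiary alcohol | CC12OC1C[C@@H](CC2)C(C)(O)CC/C=C(\C)CCC=C(C)C | intermediate
5 | TBS ether of 4 | CC12OC1C[C@@H](CC2)C(C)(O[Si](C)(C)C(C)(C)C)CC/C=C(\C)CCC=C(C)C | intermediate
6 | keto-aldehyde | O=CC[C@@H](CCC(C)=O)C(C)(O[Si](C)(C)C(C)(C)C)CC/C=C(\C)CCC=C(C)C | intermediate
7 | isopropenylmagnesium bromide | CC(=C)[Mg]Br | starting material
8 | allylic alcohol from 6 | C=C(C)C(O)C[C@@H](CCC(C)=O)C(C)(O[Si](C)(C)C(C)(C)C)CC/C=C(\C)CCC=C(C)C | intermediate
9 | ethyl vinyl ether | C=COCC | starting material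
10 | aldehyde after first Claisen | O=CCC/C(C)=C/C[C@@H](CCC(C)=O)C(C)(O[Si](C)(C)C(C)(C)C)CC/C=C(\C)CCC=C(C)C | intermediate
11 | allylic alcohol from 10 | C=C(C)C(O)CC/C(C)=C/C[C@@H](CCC(C)=O)C(C)(O[Si](C)(C)C(C)(C)C)CC/C=C(\C)CCC=C(C)C | intermediate
12 | seco keto-aldehyde after second Claisen | O=CCC/C(C)=C/CC/C(C)=C/C[C@@H](CCC(C)=O)C(C)(O[Si](C)(C)C(C)(C)C)CC/C=C(\C)CCC=C(C)C | intermediate
13 | TBS-protected macrocycle (formed as C′ epimer mixture; (S)-C′ epimer drawn) | CC(C)=CCC/C(C)=C/CC[C@](C)(O[Si](C)(C)C(C)(C)C)[C@H]1C/C=C(\C)CC/C=C(\C)CC/C=C(\C)CC1 | intermediate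
14 | colleterpenol | CC(C)=CCC/C(C)=C/CC[C@](C)(O)[C@H]1C/C=C(\C)CC/C=C(\C)CC/C=C(\C)CC1 | target

Intermediates 4, 5, 6, 8, 10, 11 and 12 are drawn with C′ unspecified because they are epimeric mixtures.

**Total step count:** 10
**Longest linear sequence:** 10 (compound 1 to compound 14)

## Three steps most likely to fail
1. **Step 9 (McMurry closure):** the yield may be low and the E/Z selectivity at C11=C12 uncertain.
   Fallback: change the closure. Convert the aldehyde of 12 to a vinyl group (Wittig) and the ketone to an isopropenyl group (Petasis or Tebbe methylenation), then close C11=C12 by ring-closing metathesis (Hoveyda–Grubbs II) and separate the E/Z isomers.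
2. **Step 2 (geranyl opening):** geranyl-Cu may attack at the γ carbon instead of the α carbon, or the Grignard/MgCl2 may rearrange the ring epoxide.
   Fallback: open the terminal epoxide of 2 with lithiated geranyl phenyl sulfone (n-BuLi, THF/HMPA), which alkylates at the α carbon. Then remove the sulfone with Pd(dppp)Cl2/LiBHEt3, which keeps the E alkene.
3. **Steps 5–8 (free methyl ketone during the Grignard and Hg/thermal Claisen cycles):** ketone addition or enolisation, or decomposition of the polyene, could occur.
   Fallback: after Step 5, protect the ketone as its dioxolane (ethylene glycol, PPTS). Then do each chain extension as Johnson–Claisen (MeC(OEt)3, EtCO2H, 140 °C) followed by DIBAL reduction of the ester to the aldehyde, which is safe once the ketone is masked. Remove the ketal (PPTS, acetone/H2O) before the McMurry step.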